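The route rests on forming the aryl–oxygen bond O1–C8a without touching the tertiary C2–O bond. Phenol 21, which carries the (Z)-allylic tertiary alcohol on C8a, is dearomatised with PhI(OAc)2: the C2 hydroxyl adds to ipso carbon C8a and gives a spiro-2,5-dihydrofuran on an ortho-quinol dienone. Acid then shifts vinyl carbon C4 from C8a to C4a, expanding the five-membered ether into the 2H-pyran ring (O1, C2, C3, C4, C4a, C8a); further oxidation delivers the quinone. The step exploits that C8a sits ortho to the C8 oxygen of the quinone ring. C2 comes from Sharpless epoxidation; the cyclohexane centres are relayed through a temporary octalone ring.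

Key step: step 13

Remark: locants O1, C2–C4, C4a, C5–C8, C8a are those of the 2H-chromene; primed locants are those of the cyclohexane.
Remark: the sense of induction of (S)-1-phenylethylamine with 2,6-dimethylcyclohexanone is assumed to match that with 2-methylcyclohexanone; if it is opposite, the (R)-amine is used.

Step 1
Reactants: 1 2,6-dimethylcyclohexanone (cis/trans mixture); 2 (S)-1-phenylethylamine; 3 methyl vinyl ketone
Product: 6 (2R)-2,6-dimethyl-2-(3-oxobutyl)cyclohexan-1-one (C6 epimer mixture), via ketimine 4 (not isolated), via Michael adduct imine 5 (not isolated)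
Conditions: 1 + 2, TsOH (cat.), toluene, Dean–Stark, reflux; 3, 40 °C; then 20% aq. AcOH, rt
Reagents that add atoms: water (O)
Why: The secondary enamine tautomer of chiral ketimine 4 adds to the enone through a cyclic aza-ene-like transition state on the face left open by the (S)-auxiliary (asymmetric Michael addition of a chiral imine), which sets the quaternary centre C1' as R, and mild acid hydrolysis returns the amine; the configuration at the tertiary α-carbon is corrected in step 2.

Step 2
Reactants: 6 (2R)-2,6-dimethyl-2-(3-oxobutyl)cyclohexan-1-one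
Product: 8 (4aR,8R)-4a,8-dimethyl-4,4a,5,6,7,8-hexahydronaphthalen-2(3H)-one, via aldol ketol 7 (not isolated)
Conditions: NaOMe, MeOH, 60 °C
Reagents that add atoms: none
Why: Intramolecular aldol condensation (Robinson annulation) closes a temporary enone ring, and reversible γ-deprotonation through the dienolate equilibrates C8 to the epimer whose methyl is equatorial and trans to the axial angular methyl, so the future C3' centre is set from C1' by thermodynamic control.

Step 3
Reactants: 8 (4aR,8R)-4a,8-dimethyl-4,4a,5,6,7,8-hexahydronaphthalen-2(3H)-one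
Product: 9 (4aR,8R)-1,8a-epoxy-4a,8-dimethyloctahydronaphthalen-2(1H)-one (epoxide configuration as formed)
Conditions: 30% H2O2, aq. NaOH, MeOH, 0 °C → rt
Reagents that add atoms: hydrogen peroxide (OO)
Why: Weitz–Scheffer nucleophilic epoxidation of the enone; the configuration of the epoxide does not matter because both of its carbons lose their stereochemistry in step 4.

Step 4
Reactants: 9 (4aR,8R)-1,8a-epoxy-4a,8-dimethyloctahydronaphthalen-2(1H)-one
Product: 11 (2R,6R)-2-(but-3-yn-1-yl)-2,6-dimethylcyclohexan-1-one, via epoxy tosylhydrazone 10 (not isolated)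
Conditions: TsNHNH2, AcOH/CH2Cl2 (1:1), −20 °C → rt
Reagents that add atoms: none
Why: Eschenmoser–Tanabe fragmentation: the α,β-epoxy tosylhydrazone opens and loses sulfinate and N2 with cleavage of the C1–C8a bond, which unravels the temporary ring into the ring ketone and a but-3-ynyl chain while the two stereocentres stay untouched under weakly acidic conditions.

Step 5
Reactants: 11 (2R,6R)-2-(but-3-yn-1-yl)-2,6-dimethylcyclohexan-1-one
Product: 12 (1R,3R)-1-(but-3-yn-1-yl)-1,3-dimethyl-2-methylidenecyclohexane
Conditions: Zn, CH2Br2, TiCl4, THF (reagent preformed at 0 °C); then 11, CH2Cl2, 0 °C → rt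
Reagents that add atoms: dibromomethane (BrCBr)
Why: Takai–Lombardo methylenation uses a non-basic gem-dimetallic reagent that converts hindered, enolisable ketones into 1,1-disubstituted alkenes without epimerising the α-stereocentre and tolerates the terminal alkyne.

Step 6
Reactants: 12 (1R,3R)-1-(but-3-yn-1-yl)-1,3-dimethyl-2-methylidenecyclohexane
Product: 14 (2E)-5-[(1R,3R)-1,3-dimethyl-2-methylidenecyclohexyl]-3-methylpent-2-en-1-ol, via alkenylalane 13 (not isolated)
Conditions: AlMe3, Cp2ZrCl2 (0.25 equiv), H2O (1 equiv), CH2Cl2, −20 °C; n-BuLi; (CH2O)n, THF, 0 °C → rt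
Reagents that add atoms: trimethylaluminium (C[Al](C)C); formaldehyde from paraformaldehyde (C=O)
Why: Zirconium-catalysed syn-carboalumination (Negishi) places methyl on the internal and aluminium on the terminal alkyne carbon, and the derived alanate adds to formaldehyde with retention of alkene geometry, so the E-trisubstituted allylic alcohol results; the hindered 1,1-disubstituted ring alkene is not carbometalated.

Step 7
Reactants: 14 (2E)-5-[(1R,3R)-1,3-dimethyl-2-methylidenecyclohexyl]-3-methylpent-2-en-1-ol
Product: 15 [(2S,3S)-3-{2-[(1R,3R)-1,3-dimethyl-2-methylidenecyclohexyl]ethyl}-3-methyloxiran-2-yl]methanol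
Conditions: Ti(OiPr)4 (10 mol %), L-(+)-diethyl tartrate (12 mol %), t-BuOOH, 4 Å MS, CH2Cl2, −20 °C
Reagents that add atoms: tert-butyl hydroperoxide (CC(C)(C)OO)
Why: Sharpless asymmetric epoxidation under reagent control: with L-(+)-tartrate the E-allylic alcohol is epoxidised on the face that gives the (2S,3S)-epoxy alcohol, which fixes the tertiary C–O centre (future C2) independently of the remote ring centres, and the isolated exocyclic alkene is inert to Ti/TBHP.

Step 8
Reactants: 15 [(2S,3S)-3-{2-[(1R,3R)-1,3-dimethyl-2-methylidenecyclohexyl]ethyl}-3-methyloxiran-2-yl]methanol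
Product: 16 (2R,3S)-2-(chloromethyl)-3-{2-[(1R,3R)-1,3-dimethyl-2-methylidenecyclohexyl]ethyl}-3-methyloxirane
Conditions: PPh3, CCl4, NaHCO3, reflux
Reagents that add atoms: carbon tetrachloride (ClC(Cl)(Cl)Cl)
Why: Appel chlorination of the primary alcohol under bicarbonate buffering proceeds at the CH2OH carbon only and leaves both epoxide centres intact (the descriptor at C2 changes only because of CIP priorities).

Step 9
Reactants: 16 (2R,3S)-2-(chloromethyl)-3-{2-[(1R,3R)-1,3-dimethyl-2-methylidenecyclohexyl]ethyl}-3-methyloxirane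
Product: 17 (3S)-5-[(1R,3R)-1,3-dimethyl-2-methylidenecyclohexyl]-3-methylpent-1-yn-3-ol
Conditions: n-BuLi (3.5 equiv), THF, −40 °C → rt; aq. NH4Cl
Reagents that add atoms: none
Why: Base-induced fragmentation of the 2,3-epoxy chloride (deprotonation at the chloromethyl carbon, β-elimination with epoxide opening, then dehydrochlorination of the chloroalkene) gives the terminal propargylic alcohol, and since no bond to the tertiary carbinol carbon is broken its configuration is retained as 3S.

Step 10
Reactants: 18 3,4-dimethoxyphenol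
Product: 19 2-iodo-4,5-dimethoxyphenol
Conditions: N-iodosuccinimide, MeCN, 0 °C, dark
Reagents that add atoms: N-iodosuccinimide (O=C1CCC(=O)N1I)
Why: Electrophilic aromatic iodination goes to C6 of the phenol, the position ortho to the hydroxyl and para to the 3-methoxy group and not flanked by two substituents.

Step 11
Reactants: 17 (3S)-5-[(1R,3R)-1,3-dimethyl-2-methylidenecyclohexyl]-3-methylpent-1-yn-3-ol; 19 2-iodo-4,5-dimethoxyphenol
Product: 20 2-{(3S)-5-[(1R,3R)-1,3-dimethyl-2-methylidenecyclohexyl]-3-hydroxy-3-methylpent-1-yn-1-yl}-4,5-dimethoxyphenol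
Conditions: PdCl2(PPh3)2 (3 mol %), CuI (5 mol %), Et3N, THF, rt, degassed
Reagents that add atoms: none
Why: Sonogashira coupling of the aryl iodide with the terminal alkyne proceeds at room temperature in the presence of the free phenol and tertiary alcohol, and the mild temperature is chosen to suppress 5-endo cyclisation of the ortho-alkynylphenol.

Step 12
Reactants: 20 2-{(3S)-5-[(1R,3R)-1,3-dimethyl-2-methylidenecyclohexyl]-3-hydroxy-3-methylpent-1-yn-1-yl}-4,5-dimethoxyphenol
Product: 21 2-{(1Z,3S)-5-[(1R,3R)-1,3-dimethyl-2-methylidenecyclohexyl]-3-hydroxy-3-methylpent-1-en-1-yl}-4,5-dimethoxyphenol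
Conditions: H2 (1 atm), Lindlar catalyst, quinoline, EtOAc, rt; used at once, acid-free work-up
Reagents that add atoms: none
Why: Lindlar semihydrogenation adds H2 syn to the alkyne and stops at the Z-alkene, which is the geometry that brings the C2 hydroxyl next to C8a; the hindered exocyclic alkene is not reduced.

Step 13
Reactants: 21 2-{(1Z,3S)-5-[(1R,3R)-1,3-dimethyl-2-methylidenecyclohexyl]-3-hydroxy-3-methylpent-1-en-1-yl}-4,5-dimethoxyphenol
Product: 24 metachromin E, via spirodienone 22 (not isolated), via chromenol 23 (not isolated)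
Conditions: PhI(OAc)2 (1.05 equiv), dry MeCN/CH2Cl2, −30 °C; CF3CO2H (0.3 equiv), −30 → 0 °C; then H2O, PhI(OAc)2 (1.2 equiv), 0 °C
Reagents that add atoms: water (O)
Why: Ligand exchange of the phenol on iodine(III) and loss of PhI make the ring electrophilic at ipso carbon C8a, which the Z-alkene holds next to the C2 hydroxyl, so that oxygen closes the 2,5-dihydrofuran O1–C2–C3=C4–C8a in a 5-exo mode and gives ortho-quinol spiroether 22 (oxidative dearomatising spiroetherification). Protonation of the dienone carbonyl then triggers a dienone–phenol 1,2-shift of vinyl carbon C4 from C8a to C4a and loss of the C4a proton rearomatises, so the five-membered spiro ether is expanded to the six-membered 2H-pyran of chromenol 23 with the aryl C8a–O1 bond in place. The closest known reaction type is the ipso-spirocyclisation/dienone–phenol rearrangement of spirocyclohexadienones to benzo-fused six-membered heterocycles. No lasting stereocentre is created: the spiro centre is transient and C2 keeps its S configuration because none of its bonds is broken. The step needs ipso attack at C8a, not capture at the para carbon C5, which the tethered nucleophile and a medium free of competing nucleophiles should secure, and carbon migration, not oxygen migration, which the higher migratory aptitude of the vinyl group and the O1-stabilised cation left at C8a should secure; C4a is the only diene terminus next to the spiro carbon. The second portion of oxidant with water converts the para-methoxyphenol 23 into the quinone by addition of water at C5 and loss of methanol.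

Compound list
1 | 2,6-dimethylcyclohexanone (cis/trans mixture) | CC1CCCC(C)C1=O | starting material
2 | (S)-1-phenylethylamine | C[C@H](N)c1ccccc1 | starting material
3 | methyl vinyl ketone | C=CC(C)=O | starting material
4 | (S)-N-(2,6-dimethylcyclohexylidene)-1-phenylethanamine (ketimine) | C[C@H](N=C1C(C)CCCC1C)c1ccccc1 | intermediate, not isolated
5 | 4-[(1R)-1,3-dimethyl-2-{[(1S)-1-phenylethyl]imino}cyclohexyl]butan-2-one (Michael adduct imine) | C[C@H](N=C1C(C)CCC[C@]1(C)CCC(C)=O)c1ccccc1 | intermediate, not isolated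
6 | (2R)-2,6-dimethyl-2-(3-oxobutyl)cyclohexan-1-one (C6 epimer mixture) | O=C1C(C)CCC[C@]1(C)CCC(C)=O | intermediate
7 | (4aR)-8a-hydroxy-4a,8-dimethyloctahydronaphthalen-2(1H)-one (aldol ketol, C8 and C8a as formed) | O=C1CC2(O)C(C)CCC[C@]2(C)CC1 | intermediate, not isolated
8 | (4aR,8R)-4a,8-dimethyl-4,4a,5,6,7,8-hexahydronaphthalen-2(3H)-one | O=C1C=C2[C@H](C)CCC[C@]2(C)CC1 | intermediate
9 | (4aR,8R)-1,8a-epoxy-4a,8-dimethyloctahydronaphthalen-2(1H)-one (epoxide configuration as formed) | O=C1C3OC32[C@H](C)CCC[C@]2(C)CC1 | intermediate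
10 | p-toluenesulfonylhydrazone of 9 | Cc1ccc(cc1)S(=O)(=O)NN=C1C3OC32[C@H](C)CCC[C@]2(C)CC1 | intermediate, not isolated
11 | (2R,6R)-2-(but-3-yn-1-yl)-2,6-dimethylcyclohexan-1-one | O=C1[C@H](C)CCC[C@]1(C)CCC#C | intermediate
12 | (1R,3R)-1-(but-3-yn-1-yl)-1,3-dimethyl-2-methylidenecyclohexane | C=C1[C@H](C)CCC[C@]1(C)CCC#C | intermediate
13 | (E)-{4-[(1R,3R)-1,3-dimethyl-2-methylidenecyclohexyl]-2-methylbut-1-en-1-yl}dimethylalane | C=C1[C@H](C)CCC[C@]1(C)CC/C(C)=C/[Al](C)C | intermediate, not isolated
14 | (2E)-5-[(1R,3R)-1,3-dimethyl-2-methylidenecyclohexyl]-3-methylpent-2-en-1-ol | C=C1[C@H](C)CCC[C@]1(C)CC/C(C)=C/CO | intermediate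
15 | [(2S,3S)-3-{2-[(1R,3R)-1,3-dimethyl-2-methylidenecyclohexyl]ethyl}-3-methyloxiran-2-yl]methanol | C=C1[C@H](C)CCC[C@]1(C)CC[C@]1(C)O[C@H]1CO | intermediate
16 | (2R,3S)-2-(chloromethyl)-3-{2-[(1R,3R)-1,3-dimethyl-2-methylidenecyclohexyl]ethyl}-3-methyloxirane | C=C1[C@H](C)CCC[C@]1(C)CC[C@]1(C)O[C@H]1CCl | intermediate
17 | (3S)-5-[(1R,3R)-1,3-dimethyl-2-methylidenecyclohexyl]-3-methylpent-1-yn-3-ol | C=C1[C@H](C)CCC[C@]1(C)CC[C@](C)(O)C#C | intermediate
18 | 3,4-dimethoxyphenol | COc1ccc(O)cc1OC | starting material
19 | 2-iodo-4,5-dimethoxyphenol | COc1cc(O)c(I)cc1OC | intermediate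
20 | 2-{(3S)-5-[(1R,3R)-1,3-dimethyl-2-methylidenecyclohexyl]-3-hydroxy-3-methylpent-1-yn-1-yl}-4,5-dimethoxyphenol | C=C1[C@H](C)CCC[C@]1(C)CC[C@](C)(O)C#Cc1cc(OC)c(OC)cc1O | intermediate
21 | 2-{(1Z,3S)-5-[(1R,3R)-1,3-dimethyl-2-methylidenecyclohexyl]-3-hydroxy-3-methylpent-1-en-1-yl}-4,5-dimethoxyphenol | C=C1[C@H](C)CCC[C@]1(C)CC[C@](C)(O)/C=C\c1cc(OC)c(OC)cc1O | intermediate
22 | (2S)-2-{2-[(1R,3R)-1,3-dimethyl-2-methylidenecyclohexyl]ethyl}-8,9-dimethoxy-2-methyl-1-oxaspiro[4.5]deca-3,7,9-trien-6-one (spiro centre as formed) | C=C1[C@H](C)CCC[C@]1(C)CC[C@@]1(C)C=CC2(O1)C=C(OC)C(OC)=CC2=O | intermediate, not isolated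
23 | (2S)-2-{2-[(1R,3R)-1,3-dimethyl-2-methylidenecyclohexyl]ethyl}-5,6-dimethoxy-2-methyl-2H-chromen-8-ol | C=C1[C@H](C)CCC[C@]1(C)CC[C@@]1(C)C=Cc2c(OC)c(OC)cc(O)c2O1 | intermediate, not isolated
24 | metachromin E, (2S)-2-{2-[(1R,3R)-1,3-dimethyl-2-methylidenecyclohexyl]ethyl}-6-methoxy-2-methyl-2H-chromene-5,8-dione | C=C1[C@H](C)CCC[C@]1(C)CC[C@@]1(C)C=CC2=C(O1)C(=O)C=C(OC)C2=O | target

Total step count: 13
Longest linear sequence: 12 steps (steps 1–9 and 11–13)

Steps most likely to fail

Step 13. The oxidised ring may be captured at the para carbon C5 by acetate or adventitious water before the tertiary hydroxyl closes on C8a. The extended cation may also undergo a semipinacol shift at C2, or acid may ionise the tertiary allylic C2–O bond and erode the C2 configuration. The fallback gives up the spiro intermediate and closes the pyran by conjugate addition to a quinone, which also leaves the C2–O bond untouched. It sets out from alkynol 17. Sonogashira coupling with purchased 2-iodo-6-methoxyphenol F1 (PdCl2(PPh3)2, CuI, Et3N) should give the alkynyl phenol F2, and Lindlar semihydrogenation the Z-alkenyl phenol F3. Oxidation of this phenol at its free para position (salcomine, O2, DMF) should give the methoxyquinone F4, which carries the side chain on C4a and hydrogen on C8a. Intramolecular oxa-Michael addition of the tertiary hydroxyl to C8a (cat. Et3N, CH2Cl2) should then give the chromene hydroquinone F5, which is oxidised in the same flask by air or Ag2O, and the route is rejoined at 24.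

Step 11. The free ortho-alkynylphenol may cyclise under Pd/Cu to a 2-substituted benzofuran, or the electron-rich iodophenol may be oxidised. The fallback masks the phenol and so removes the nucleophile. It sets out from 19. Acetylation (Ac2O, pyridine) should give 2-iodo-4,5-dimethoxyphenyl acetate F6, Sonogashira coupling with 17 the alkynyl aryl acetate F7, and Lindlar semihydrogenation the Z-alkenyl aryl acetate F8. Methanolysis (K2CO3, MeOH, 0 °C) then returns to the route at 21.

Step 5. Methylene transfer to a carbonyl flanked by a quaternary and a tertiary carbon may stall, or enolisation may epimerise C6. The fallback is a Peterson olefination in two stages from 11. Addition of Me3SiCH2Li in the presence of CeCl3 (THF, −78 °C, excess to cover the alkyne C–H) should give the β-hydroxysilane F9, and elimination with KH in THF returns to the route at 12.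

Further compounds
F1 | step 13 | 2-iodo-6-methoxyphenol (purchased) | COc1cccc(I)c1O
F2 | step 13 | 2-{(3S)-5-[(1R,3R)-1,3-dimethyl-2-methylidenecyclohexyl]-3-hydroxy-3-methylpent-1-yn-1-yl}-6-methoxyphenol | C=C1[C@H](C)CCC[C@]1(C)CC[C@](C)(O)C#Cc1cccc(OC)c1O
F3 | step 13 | 2-{(1Z,3S)-5-[(1R,3R)-1,3-dimethyl-2-methylidenecyclohexyl]-3-hydroxy-3-methylpent-1-en-1-yl}-6-methoxyphenol | C=C1[C@H](C)CCC[C@]1(C)CC[C@](C)(O)/C=C\c1cccc(OC)c1O
F4 | step 13 | 2-{(1Z,3S)-5-[(1R,3R)-1,3-dimethyl-2-methylidenecyclohexyl]-3-hydroxy-3-methylpent-1-en-1-yl}-6-methoxycyclohexa-2,5-diene-1,4-dione | C=C1[C@H](C)CCC[C@]1(C)CC[C@](C)(O)/C=C\C1=CC(=O)C=C(OC)C1=O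
F5 | step 13 | (2S)-2-{2-[(1R,3R)-1,3-dimethyl-2-methylidenecyclohexyl]ethyl}-6-methoxy-2-methyl-2H-chromene-5,8-diol | C=C1[C@H](C)CCC[C@]1(C)CC[C@@]1(C)C=Cc2c(O1)c(O)cc(OC)c2O
F6 | step 11 | 2-iodo-4,5-dimethoxyphenyl acetate | CC(=O)Oc1cc(OC)c(OC)cc1I
F7 | step 11 | 2-{(3S)-5-[(1R,3R)-1,3-dimethyl-2-methylidenecyclohexyl]-3-hydroxy-3-methylpent-1-yn-1-yl}-4,5-dimethoxyphenyl acetate | C=C1[C@H](C)CCC[C@]1(C)CC[C@](C)(O)C#Cc1cc(OC)c(OC)cc1OC(C)=O
F8 | step 11 | 2-{(1Z,3S)-5-[(1R,3R)-1,3-dimethyl-2-methylidenecyclohexyl]-3-hydroxy-3-methylpent-1-en-1-yl}-4,5-dimethoxyphenyl acetate | C=C1[C@H](C)CCC[C@]1(C)CC[C@](C)(O)/C=C\c1cc(OC)c(OC)cc1OC(C)=O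
F9 | step 5 | (2R,6R)-2-(but-3-yn-1-yl)-2,6-dimethyl-1-[(trimethylsilyl)methyl]cyclohexan-1-ol (carbinol centre as formed) | C[Si](C)(C)CC1(O)[C@H](C)CCC[C@]1(C)CCC#C
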